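# Proposed total synthesis of gericudranin E, (2R,3R)-3,5,7-trihydroxy-6-(4-hydroxybenzyl)-2-(4-hydroxyphenyl)chroman-4-one

Flavonoid numbering is used throughout (O1, C2, C3, C4, C4a, C5–C8, C8a; ring B atoms primed).

## Structural features

Gericudranin E is a trans-dihydroflavonol: a chroman-4-one in which aromatic ring A is fused to the oxygen heterocycle, ring C, and C2 of ring C carries the 4-hydroxyphenyl ring B. Ring A has hydroxyls at C5 and C7, the ring oxygen O1 at C8a, a hydrogen at C8, and a 4-hydroxybenzyl group at C6, which lies between the two hydroxyls and para to O1. The stereocentres C2 (R) and C3 (R) are adjacent and trans, with aryl and hydroxyl both equatorial. C3 is α to the C4 carbonyl and can therefore be corrected; C2 is a benzylic ether carbon and is lost whenever the C2–O1 bond ionizes or ring C opens. The fragile features are the β-aryloxy ketone (base opens ring C, and air then leads to the flavonol), the free 4'-hydroxyl (a quinone methide path to C2 epimerization) and, in intermediates, any carbinol at C4, which is benzylic to a trioxygenated ring and ionizes with traces of acid. The real difficulties are to place the benzyl group at C6 and not at the equally activated C8, and to set the absolute configuration at C2 with the C3 hydroxyl trans to it. The first is answered by building ring A from a precursor in which both positions ortho to the future O1 are equivalent. The key step exploits two facts: O3 is trans to the C2 aryl group, and C4 is a carbonyl carbon benzylic to ring A. Both oxygens can therefore come from one syn addition to the C3=C4 bond of a flav-3-ene on the face opposite the aryl group, after which only the benzylic C4 hydroxyl needs oxidizing.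

## Logic of the disconnections

**18 from 17.** The four aryl O–CH2Ph bonds are cut. One kind of protecting group means one neutral hydrogenolysis at the end, which suits a product that tolerates neither base nor strong acid. The demand on the forward step is that the C4 carbonyl and the benzylic C2–O1 bond survive the hydrogenation.

**17 from 16.** The C4 carbonyl is taken back to a C4 carbinol. This turns the ketol into a vicinal diol that an alkene can deliver. The forward step must oxidize the benzylic C4 hydroxyl and leave the C3 hydroxyl, without cleaving the C3–C4 bond.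

**16 from 15.** The C3–O and C4–O bonds are cut together. This removes two stereocentres and leaves C2 as the only one. The forward step must add both oxygens to the face of C3=C4 opposite the C2 aryl group; only the C3 outcome is carried to the target.

**15 from 14.** The C3=C4 bond is cut. Ring C becomes an open aryl ether with two alkene termini. The forward metathesis must close a six-membered ring without touching the ionizable C2–O1 bond.

**14 from 9 and 13.** The O1–C2 bond is cut. This separates the ring A phenol from a three-carbon unit carrying ring B and is the point at which absolute configuration enters. The forward step must be branched-selective, enantioselective and O-selective with an electron-rich, ortho-substituted phenoxide.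

**9 from 8, and 8 from 7.** The propenyl double bond is moved back to an allyl group, and the C4a–C4 bond is then cut back to an O1-allyl ether. The oxygen that has to be masked while O5 and O7 are benzylated thus carries the carbon that becomes C4, so no deprotection, formylation or methylenation is needed. Because both positions ortho to O1 in 7 are equivalent, the sigmatropic shift can give only one product. The forward steps need benzyl ethers that survive about 190 °C and an isomerization catalyst that tolerates a free phenol.

**7 from 6, and 6 from 3 and 5 (made from 4).** The benzylic C–H bond is taken back to a carbinol, and the bond between the carbinol carbon and the future 4-hydroxybenzyl ring is cut. Placing the one-carbon link on the ring A aldehyde fixes the benzyl group between the two benzyloxy groups and para to O1, which settles the C6 against C8 question. The forward reduction must trap a very stabilized diarylmethyl cation with hydride before it alkylates another arene.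

**3 from 2, and 2 from 1.** Two O–benzyl bonds and one O–allyl bond are cut. The 4-hydroxyl of 1 is the only one not hydrogen-bonded to the formyl group and the most acidic, so it can be alkylated first. The forward mono-allylation must stop after one alkylation.

**13 from 12, 12 from 11, 11 from 10.** The carbonate C–O bond, the ester oxidation level and the C=C bond are cut in turn. The forward sequence must give the (E)-alkene and a 1,2-reduction.

## Other disconnections considered

**Alternative 1:** The cut removes ring A altogether (C8–C8a, C5–C6, C7–C8, C4a–C5). Ring C is left as the enantiopure diazo ketone A2, and the 4-(benzyloxy)benzyl group sits on the siloxyalkyne A3. In the forward direction, irradiation of A2 would trigger a Wolff rearrangement. A ketene–alkyne [2+2] cycloaddition with A3, a four-electron ring opening and a six-electron electrocyclization on warming should then give A1.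

- In its favour: the substitution pattern of ring A is dictated by the polarity of the two partners, and the C4 carbonyl is in place from the start. No acid-labile C4 carbinol such as 16 is ever handled, and on this point the alternative is better than the chosen plan.
- On regiocontrol of the C6 benzyl group the two plans are equal: symmetry in one, polarity in the other.
- Against it: both stereocentres must already be present in A2, with C3 next to a ketone during photolysis and heating. The enone of A2 competes for the light. A1 still needs a desilylation as well as a hydrogenolysis.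
- Mechanism: a four-stage pericyclic cascade has more places to diverge than a single cycloaddition.
- Step economy: A2 and A3 each need a synthesis of their own, so the route would be clearly longer than the chosen one.

**Alternative 2:** The cut is the C2–C3 bond, seen as the result of a 1,2-shift. The precursor is the hydroxy aldehyde A5, a 2-aryl-3-hydroxy-2,3-dihydrobenzofuran-3-carbaldehyde. In the forward direction, a chelating aluminium alkoxide would hold the carbinol and formyl oxygens syn. C2 would migrate with retention from the carbinol carbon to the formyl carbon; the carbinol carbon becomes C4 and the five-membered ring expands to ring C, giving A4, which is the same compound as 17.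

- In its favour: the step is redox-neutral and needs neither osmium nor a separate diol oxidation. Here it is better than the chosen plan by one operation between ring C and 17; from 17 onwards the two plans are identical.
- Against it: in the chelate model the configuration of the carbinol carbon of A5 is relayed to C3. A5 therefore needs two defined centres, one of them quaternary, and the stereochemical problem is moved rather than simplified.
- The electron-rich aryl carbon C3a is equally well aligned for migration, which would give the isomeric 4-hydroxychroman-3-one skeleton.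
- The tertiary benzylic carbinol of A5 ionizes as readily as C4 of 16.
- Step economy: the path to A5 is expected to be longer than the path to 15.

**Alternative 3:** The cut is C8–C8a and C4a–C5. Ring A is assembled from the four-carbon bis(silyloxy)diene A8 and the two alkene carbons of the bromodihydropyranone A7. In the forward direction, a silyl triflate should promote conjugate addition of the diene terminus to C8a. Cyclization of C4a onto the ester carbon would follow, with aromatization by loss of bromide, the methoxy group and the silyl groups, to give A6.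

- In its favour: the assembly is convergent, and ring A appears with free 5- and 7-hydroxyls, so only three benzyl ethers are carried. On protecting-group economy for ring A this is better than the chosen plan. C6 regiochemistry is fixed by the diene, which is equal to the chosen plan.
- Against it: A7 must carry both stereocentres through a strong Lewis acid. Its C2–O1 bond is benzylic and para-alkoxy-activated and can ionize, and after the conjugate addition O1 can be expelled in a β-elimination that competes with ring closure.
- Mechanism: a multi-event domino sequence is harder to steer than one cycloaddition.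
- Step economy: A7 and A8 need their own syntheses, so the total is expected to be equal to or longer than the chosen route.

Key step: step 12

**Assumptions and remarks**

- The (Sa,Sc,Sc) antipode of the binaphthol-derived N,N-bis(1-phenylethyl)phosphoramidite is taken to deliver the (S) ether 14. If the sense of induction on this substrate is the opposite, the (Ra,Rc,Rc) antipode is used and nothing else changes.
- The descriptor at C2 changes from S in 14 and 15 to R in 16–18 without any change in geometry. Once C3 carries oxygen it outranks the aryl group in the CIP order.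
- Intermediates 14, 15 and 16 are kept away from acid and light, because the C2–O1 bond of 14 and 15 and the C4 carbinol of 16 ionize easily.
- Allyl bromide, benzyl bromide, triethyl phosphonoacetate and methyl chloroformate are treated as commercial reagents.

## Route

Step 1
Reactants: 1 2,4,6-trihydroxybenzaldehyde
Product: 2 4-(allyloxy)-2,6-dihydroxybenzaldehyde
Conditions: allyl bromide (1.05 equiv), KHCO3 (1.2 equiv), DMF, 40 °C
Reagents that add atoms: allyl bromide, C=CCBr
Why: Williamson etherification; hydrogencarbonate ionizes only the 4-hydroxyl, which is para to the formyl group and not hydrogen-bonded, while the two ortho hydroxyls stay chelated and unreactive.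

Step 2
Reactants: 2 4-(allyloxy)-2,6-dihydroxybenzaldehyde
Product: 3 4-(allyloxy)-2,6-bis(benzyloxy)benzaldehyde
Conditions: BnBr (2.5 equiv), K2CO3 (3 equiv), DMF, 60 °C
Reagents that add atoms: benzyl bromide, BrCc1ccccc1
Why: Williamson etherification of the two equivalent chelated phenols under stronger base and heat; no selectivity is needed and the allyl ether is inert.

Step 3
Reactants: 3 4-(allyloxy)-2,6-bis(benzyloxy)benzaldehyde; 4 1-(benzyloxy)-4-bromobenzene
Product: 6 [4-(allyloxy)-2,6-bis(benzyloxy)phenyl][4-(benzyloxy)phenyl]methanol (racemic), via [4-(benzyloxy)phenyl]magnesium bromide 5 (not isolated)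
Conditions: 4, Mg, THF, 40 °C; then 3, THF, 0 °C → rt; aq NH4Cl
Reagents that add atoms: magnesium, [Mg] (enters 5 only and is lost on work-up)
Why: Grignard addition of an aryl nucleophile to a non-enolizable aldehyde; the carbinol centre is racemic and is removed in step 4.

Step 4
Reactants: 6 [4-(allyloxy)-2,6-bis(benzyloxy)phenyl][4-(benzyloxy)phenyl]methanol
Product: 7 5-(allyloxy)-1,3-bis(benzyloxy)-2-[4-(benzyloxy)benzyl]benzene
Conditions: Et3SiH (3 equiv), CF3CO2H (2 equiv), CH2Cl2, −20 → 0 °C
Reagents that add atoms: none
Why: Ionic hydrogenation; the diarylmethyl cation, stabilized by four alkoxy groups, forms in cold acid and is trapped by silane hydride, and excess silane at high dilution should outrun Friedel–Crafts self-alkylation while allyl and benzyl ethers survive.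

Step 5
Reactants: 7 5-(allyloxy)-1,3-bis(benzyloxy)-2-[4-(benzyloxy)benzyl]benzene
Product: 8 2-allyl-3,5-bis(benzyloxy)-4-[4-(benzyloxy)benzyl]phenol
Conditions: N,N-diethylaniline, 190 °C, argon
Reagents that add atoms: none
Why: Aromatic Claisen rearrangement; the [3,3] shift can reach only the two equivalent free ortho positions, so one product is expected, and it frees the O1 hydroxyl while placing the future C4 on C4a.

Step 6
Reactants: 8 2-allyl-3,5-bis(benzyloxy)-4-[4-(benzyloxy)benzyl]phenol
Product: 9 3,5-bis(benzyloxy)-4-[4-(benzyloxy)benzyl]-2-[(1E)-prop-1-en-1-yl]phenol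
Conditions: RuClH(CO)(PPh3)3 (5 mol %), toluene, 80 °C
Reagents that add atoms: none
Why: Metal hydride alkene isomerization by insertion and β-hydride elimination, driven by conjugation with the arene; the (E) isomer should dominate and any (Z) isomer is equally usable in step 11.

Step 7
Reactants: 10 4-(benzyloxy)benzaldehyde
Product: 11 ethyl (2E)-3-[4-(benzyloxy)phenyl]prop-2-enoate
Conditions: (EtO)2P(O)CH2CO2Et, NaH, THF, 0 °C → rt
Reagents that add atoms: triethyl phosphonoacetate, CCOC(=O)CP(=O)(OCC)OCC
Why: Horner–Wadsworth–Emmons olefination; the stabilized phosphonate anion gives the (E)-enoate.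

Step 8
Reactants: 11 ethyl (2E)-3-[4-(benzyloxy)phenyl]prop-2-enoate
Product: 12 (2E)-3-[4-(benzyloxy)phenyl]prop-2-en-1-ol
Conditions: i-Bu2AlH (2.3 equiv), CH2Cl2, −78 → 0 °C; aq KNaC4H4O6
Reagents that add atoms: none
Why: 1,2-Reduction of an enoate by an aluminium hydride, which leaves the conjugated alkene and the benzyl ether untouched.

Step 9
Reactants: 12 (2E)-3-[4-(benzyloxy)phenyl]prop-2-en-1-ol
Product: 13 (2E)-3-[4-(benzyloxy)phenyl]prop-2-en-1-yl methyl carbonate
Conditions: ClCO2Me (1.5 equiv), pyridine, CH2Cl2, 0 °C
Reagents that add atoms: methyl chloroformate, COC(=O)Cl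
Why: Acylation of a primary allylic alcohol to give the leaving group for allylic substitution.

Step 10
Reactants: 9 3,5-bis(benzyloxy)-4-[4-(benzyloxy)benzyl]-2-[(1E)-prop-1-en-1-yl]phenol; 13 (2E)-3-[4-(benzyloxy)phenyl]prop-2-en-1-yl methyl carbonate
Product: 14 1,3-bis(benzyloxy)-2-[4-(benzyloxy)benzyl]-5-{[(1S)-1-[4-(benzyloxy)phenyl]prop-2-en-1-yl]oxy}-4-[(1E)-prop-1-en-1-yl]benzene
Conditions: 9, n-BuLi (1.0 equiv), THF, 0 °C; then 13 (1.1 equiv), [Ir(cod)Cl]2 (2 mol %), (Sa,Sc,Sc)-binaphthol N,N-bis(1-phenylethyl)phosphoramidite (4 mol %, pre-activated with n-PrNH2), THF, rt, dark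
Reagents that add atoms: none
Why: Iridium-catalysed asymmetric allylic etherification; the carbonate ionizes to an allyl iridium complex and the lithium phenoxide attacks the aryl-substituted terminus on the face left open by the cyclometalated phosphoramidite, which should give the branched (S) ether with O-alkylation favoured over C-alkylation.

Step 11
Reactants: 14 1,3-bis(benzyloxy)-2-[4-(benzyloxy)benzyl]-5-{[(1S)-1-[4-(benzyloxy)phenyl]prop-2-en-1-yl]oxy}-4-[(1E)-prop-1-en-1-yl]benzene
Product: 15 (2S)-5,7-bis(benzyloxy)-6-[4-(benzyloxy)benzyl]-2-[4-(benzyloxy)phenyl]-2H-chromene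
Conditions: second-generation Grubbs catalyst (H2IMes)(PCy3)Cl2Ru=CHPh (5 mol %), CH2Cl2 (0.01 M), 40 °C, dark
Reagents that add atoms: none
Why: Ring-closing metathesis; the catalyst loads on the terminal vinyl group and closes onto the propenyl group to form C3=C4 in a six-membered ring with loss of propene, and C2 is not involved.

Step 12
Reactants: 15 (2S)-5,7-bis(benzyloxy)-6-[4-(benzyloxy)benzyl]-2-[4-(benzyloxy)phenyl]-2H-chromene
Product: 16 (2R,3S,4S)-5,7-bis(benzyloxy)-6-[4-(benzyloxy)benzyl]-2-[4-(benzyloxy)phenyl]chromane-3,4-diol
Conditions: OsO4 (2 mol %), N-methylmorpholine N-oxide (1.5 equiv), acetone/THF/H2O, 0 °C → rt, dark; aq Na2SO3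
Reagents that add atoms: osmium tetroxide, O=[Os](=O)(=O)=O; N-methylmorpholine N-oxide, C[N+]1([O-])CCOCC1; water, O
Why: OsO4 adds across the electron-rich styrenic C3=C4 bond in a concerted [3+2] cycloaddition, so both C–O bonds form on one face and the diol must be 3,4-cis; the amine oxide reoxidizes the hexavalent osmium glycolate and water releases the diol. The closest known reaction type is the osmium-catalysed (Upjohn) dihydroxylation of 2-substituted 2H-chromenes and flav-3-enes, which gives 2,3-trans-3,4-cis diols. No ring is closed. C2 is the only sp3 centre next to the alkene and its aryl group lies over one face of the heterocycle, so the reagent should approach from the other face; C3 (S) and C4 (S) are thus both set by C2, with the oxygens anti to the aryl group. The selectivity needed is facial only: both alkene carbons receive oxygen, so there is no regiochemical question, and the propenyl group left in step 11, so C3=C4 is the only alkene. The benzyl ethers and the diarylmethane are inert to OsO4 under these neutral conditions. Only the C3 configuration is carried to the target, since C4 becomes a carbonyl in step 13. Compound 16 ionizes at C4 with acid and should be purified on base-washed silica or used crude.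

Step 13
Reactants: 16 (2R,3S,4S)-5,7-bis(benzyloxy)-6-[4-(benzyloxy)benzyl]-2-[4-(benzyloxy)phenyl]chromane-3,4-diol
Product: 17 (2R,3R)-5,7-bis(benzyloxy)-6-[4-(benzyloxy)benzyl]-2-[4-(benzyloxy)phenyl]-3-hydroxychroman-4-one
Conditions: activated MnO2 (15 equiv), CH2Cl2, rt
Reagents that add atoms: none
Why: Benzylic alcohol oxidation on MnO2, a known conversion of chroman-3,4-diols into 3-hydroxychroman-4-ones; the C4 carbinol is activated by ring A and the C3 carbinol is not, and the neutral surface avoids ionization at C4 and leaves C2 and C3 untouched.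

Step 14
Reactants: 17 (2R,3R)-5,7-bis(benzyloxy)-6-[4-(benzyloxy)benzyl]-2-[4-(benzyloxy)phenyl]-3-hydroxychroman-4-one
Product: 18 (2R,3R)-3,5,7-trihydroxy-6-(4-hydroxybenzyl)-2-(4-hydroxyphenyl)chroman-4-one (gericudranin E)
Conditions: H2 (1 atm), Pd/C (10% Pd), EtOAc/MeOH, rt
Reagents that add atoms: none
Why: Hydrogenolysis of four aryl benzyl ethers under neutral conditions; stopped at full debenzylation, it should spare the chelated C4 carbonyl and the C2–O1 bond, so both stereocentres are carried through unchanged.

## Compound list

1 | 2,4,6-trihydroxybenzaldehyde | O=Cc1c(O)cc(O)cc1O | starting material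
2 | 4-(allyloxy)-2,6-dihydroxybenzaldehyde | O=Cc1c(O)cc(OCC=C)cc1O | intermediate
3 | 4-(allyloxy)-2,6-bis(benzyloxy)benzaldehyde | O=Cc1c(OCc2ccccc2)cc(OCC=C)cc1OCc1ccccc1 | intermediate
4 | 1-(benzyloxy)-4-bromobenzene | Brc1ccc(OCc2ccccc2)cc1 | starting material
5 | [4-(benzyloxy)phenyl]magnesium bromide (formed in the flask, not isolated) | Br[Mg]c1ccc(OCc2ccccc2)cc1 | intermediate
6 | [4-(allyloxy)-2,6-bis(benzyloxy)phenyl][4-(benzyloxy)phenyl]methanol (racemic) | OC(c1ccc(OCc2ccccc2)cc1)c1c(OCc2ccccc2)cc(OCC=C)cc1OCc1ccccc1 | intermediate
7 | 5-(allyloxy)-1,3-bis(benzyloxy)-2-[4-(benzyloxy)benzyl]benzene | C=CCOc1cc(OCc2ccccc2)c(Cc2ccc(OCc3ccccc3)cc2)c(OCc2ccccc2)c1 | intermediate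
8 | 2-allyl-3,5-bis(benzyloxy)-4-[4-(benzyloxy)benzyl]phenol | Oc1cc(OCc2ccccc2)c(Cc2ccc(OCc3ccccc3)cc2)c(OCc2ccccc2)c1CC=C | intermediate
9 | 3,5-bis(benzyloxy)-4-[4-(benzyloxy)benzyl]-2-[(1E)-prop-1-en-1-yl]phenol | Oc1cc(OCc2ccccc2)c(Cc2ccc(OCc3ccccc3)cc2)c(OCc2ccccc2)c1/C=C/C | intermediate
10 | 4-(benzyloxy)benzaldehyde | O=Cc1ccc(OCc2ccccc2)cc1 | starting material
11 | ethyl (2E)-3-[4-(benzyloxy)phenyl]prop-2-enoate | CCOC(=O)/C=C/c1ccc(OCc2ccccc2)cc1 | intermediate
12 | (2E)-3-[4-(benzyloxy)phenyl]prop-2-en-1-ol | OC/C=C/c1ccc(OCc2ccccc2)cc1 | intermediate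
13 | (2E)-3-[4-(benzyloxy)phenyl]prop-2-en-1-yl methyl carbonate | COC(=O)OC/C=C/c1ccc(OCc2ccccc2)cc1 | intermediate
14 | 1,3-bis(benzyloxy)-2-[4-(benzyloxy)benzyl]-5-{[(1S)-1-[4-(benzyloxy)phenyl]prop-2-en-1-yl]oxy}-4-[(1E)-prop-1-en-1-yl]benzene | C=C[C@@H](c1ccc(OCc2ccccc2)cc1)Oc1cc(OCc2ccccc2)c(Cc2ccc(OCc3ccccc3)cc2)c(OCc2ccccc2)c1/C=C/C | intermediate
15 | (2S)-5,7-bis(benzyloxy)-6-[4-(benzyloxy)benzyl]-2-[4-(benzyloxy)phenyl]-2H-chromene | C1=C[C@@H](c2ccc(OCc3ccccc3)cc2)Oc2cc(OCc3ccccc3)c(Cc3ccc(OCc4ccccc4)cc3)c(OCc3ccccc3)c21 | intermediate
16 | (2R,3S,4S)-5,7-bis(benzyloxy)-6-[4-(benzyloxy)benzyl]-2-[4-(benzyloxy)phenyl]chromane-3,4-diol | O[C@H]1c2c(OCc3ccccc3)c(Cc3ccc(OCc4ccccc4)cc3)c(OCc3ccccc3)cc2O[C@H](c2ccc(OCc3ccccc3)cc2)[C@H]1O | intermediate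
17 | (2R,3R)-5,7-bis(benzyloxy)-6-[4-(benzyloxy)benzyl]-2-[4-(benzyloxy)phenyl]-3-hydroxychroman-4-one | O=C1c2c(OCc3ccccc3)c(Cc3ccc(OCc4ccccc4)cc3)c(OCc3ccccc3)cc2O[C@H](c2ccc(OCc3ccccc3)cc2)[C@H]1O | intermediate
18 | (2R,3R)-3,5,7-trihydroxy-6-(4-hydroxybenzyl)-2-(4-hydroxyphenyl)chroman-4-one (gericudranin E) | O=C1c2c(cc(O)c(Cc3ccc(O)cc3)c2O)O[C@H](c2ccc(O)cc2)[C@H]1O | target

## Step count and least certain steps

Total step count: 14. Longest linear sequence: 11 (steps 1–6 and 10–14); the side branch to 13 is steps 7–9.

**Step 12 (key step).** The most likely failures are incomplete facial discrimination and loss of material by ionization at C4 on acidic supports. The aryl group at C2 is the only control element and shields less if it sits pseudo-equatorial.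

The fallback sets out from 15 and returns at 17. It moves the stereochemical task from kinetic face selection to thermodynamic control at C3. The dihydroxylation is run as before, and the crude mixture of 16 and the all-cis isomer (2R,3R,4R)-5,7-bis(benzyloxy)-6-[4-(benzyloxy)benzyl]-2-[4-(benzyloxy)phenyl]chromane-3,4-diol F1 is oxidized on MnO2 without separation. The minor component then becomes the 2,3-cis ketol (2R,3S)-5,7-bis(benzyloxy)-6-[4-(benzyloxy)benzyl]-2-[4-(benzyloxy)phenyl]-3-hydroxychroman-4-one F2, in which C3 is α to the carbonyl. Brief treatment with a weak base (NaOAc, EtOH, 40 °C) should equilibrate C3 through the enediol toward the diequatorial isomer 17. C2 is not enolizable, and with the 4'-oxygen benzylated it has no quinone methide path. The base is kept weak so that ring C does not open by β-elimination.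

**Step 10.** Three things may go wrong:

- erosion of enantiomeric purity and drift to the linear ether, because the product is a para-alkoxy-activated allylic benzylic ether that the iridium catalyst can ionize again;
- slow reaction of the ortho-substituted phenoxide;
- C-alkylation at the free, strongly activated C8 position.

The fallback sets out from 10 and 9 and returns at 14. It separates the stereogenic event from the C–O bond formation. Vinylmagnesium bromide adds to 10 to give racemic 1-[4-(benzyloxy)phenyl]prop-2-en-1-ol F3. Lipase-catalysed acetylation (Candida antarctica lipase B, vinyl acetate) should acylate the (R) enantiomer, giving (1R)-1-[4-(benzyloxy)phenyl]prop-2-en-1-yl acetate F4, which is separated from the unreacted (S) alcohol. Methanolysis (K2CO3, MeOH) gives (1R)-1-[4-(benzyloxy)phenyl]prop-2-en-1-ol F5. A Mitsunobu reaction of F5 with 9 (PPh3, diisopropyl azodicarboxylate, toluene, −20 °C) forms O1–C2 with inversion and gives 14. The weak point of this fallback is partial ionization of the activated oxyphosphonium intermediate, which is why low temperature and a non-polar solvent are specified.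

**Step 13.** The likely failure is glycol cleavage of the cis-diol on the manganese surface in competition with benzylic oxidation; ionization at C4 is a second risk if the oxidant is acidic.

The fallback sets out from 16 and returns at 17. It replaces chemoselective oxidation by protection, oxidation and deprotection. Silylation (Et3SiCl, imidazole, CH2Cl2, −20 °C) should take place at the C3 hydroxyl, which is equatorial and free of the peri interaction with the 5-benzyloxy group. This gives (2R,3S,4S)-5,7-bis(benzyloxy)-6-[4-(benzyloxy)benzyl]-2-[4-(benzyloxy)phenyl]-3-[(triethylsilyl)oxy]chroman-4-ol F6; the regiochemistry is the point to verify. Dess–Martin periodinane buffered with NaHCO3 then oxidizes the only free hydroxyl to give (2R,3R)-5,7-bis(benzyloxy)-6-[4-(benzyloxy)benzyl]-2-[4-(benzyloxy)phenyl]-3-[(triethylsilyl)oxy]chroman-4-one F7. Desilylation with HF·pyridine in THF returns 17.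

**Step 5 (and step 6).** Prolonged heating at 190 °C may cause thermal loss or migration of benzyl groups, or cyclization of the ortho-allylphenol onto its own hydroxyl. In step 6 the ruthenium hydride may be sluggish with a free phenol.

The fallback sets out from 7 and returns at 15. It discards the allyl carbons and brings in C4 by formylation:

1. Deallylation with Pd(PPh3)4 and morpholine gives 3,5-bis(benzyloxy)-4-[4-(benzyloxy)benzyl]phenol F8.
2. Ortho-formylation (MgCl2, Et3N, paraformaldehyde, MeCN, reflux) at either of the two equivalent positions gives 4,6-bis(benzyloxy)-5-[4-(benzyloxy)benzyl]-2-hydroxybenzaldehyde F9.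
3. Wittig methylenation (Ph3P=CH2, 2.2 equiv, THF) gives 3,5-bis(benzyloxy)-4-[4-(benzyloxy)benzyl]-2-vinylphenol F10.
4. Etherification with 13 under the conditions of step 10 gives 1,3-bis(benzyloxy)-2-[4-(benzyloxy)benzyl]-5-{[(1S)-1-[4-(benzyloxy)phenyl]prop-2-en-1-yl]oxy}-4-vinylbenzene F11.
5. Ring-closing metathesis under the conditions of step 11 gives 15 with loss of ethene.

This costs three more steps.

## Further compounds

F1 | step 12 | (2R,3R,4R)-5,7-bis(benzyloxy)-6-[4-(benzyloxy)benzyl]-2-[4-(benzyloxy)phenyl]chromane-3,4-diol | O[C@@H]1c2c(OCc3ccccc3)c(Cc3ccc(OCc4ccccc4)cc3)c(OCc3ccccc3)cc2O[C@H](c2ccc(OCc3ccccc3)cc2)[C@@H]1O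
F2 | step 12 | (2R,3S)-5,7-bis(benzyloxy)-6-[4-(benzyloxy)benzyl]-2-[4-(benzyloxy)phenyl]-3-hydroxychroman-4-one | O=C1c2c(OCc3ccccc3)c(Cc3ccc(OCc4ccccc4)cc3)c(OCc3ccccc3)cc2O[C@H](c2ccc(OCc3ccccc3)cc2)[C@@H]1O
F3 | step 10 | 1-[4-(benzyloxy)phenyl]prop-2-en-1-ol (racemic) | C=CC(O)c1ccc(OCc2ccccc2)cc1
F4 | step 10 | (1R)-1-[4-(benzyloxy)phenyl]prop-2-en-1-yl acetate | C=C[C@@H](OC(C)=O)c1ccc(OCc2ccccc2)cc1
F5 | step 10 | (1R)-1-[4-(benzyloxy)phenyl]prop-2-en-1-ol | C=C[C@@H](O)c1ccc(OCc2ccccc2)cc1
F6 | step 13 | (2R,3S,4S)-5,7-bis(benzyloxy)-6-[4-(benzyloxy)benzyl]-2-[4-(benzyloxy)phenyl]-3-[(triethylsilyl)oxy]chroman-4-ol | O[C@H]1c2c(OCc3ccccc3)c(Cc3ccc(OCc4ccccc4)cc3)c(OCc3ccccc3)cc2O[C@H](c2ccc(OCc3ccccc3)cc2)[C@H]1O[Si](CC)(CC)CC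
F7 | step 13 | (2R,3R)-5,7-bis(benzyloxy)-6-[4-(benzyloxy)benzyl]-2-[4-(benzyloxy)phenyl]-3-[(triethylsilyl)oxy]chroman-4-one | O=C1c2c(OCc3ccccc3)c(Cc3ccc(OCc4ccccc4)cc3)c(OCc3ccccc3)cc2O[C@H](c2ccc(OCc3ccccc3)cc2)[C@H]1O[Si](CC)(CC)CC
F8 | step 5 | 3,5-bis(benzyloxy)-4-[4-(benzyloxy)benzyl]phenol | Oc1cc(OCc2ccccc2)c(Cc2ccc(OCc3ccccc3)cc2)c(OCc2ccccc2)c1
F9 | step 5 | 4,6-bis(benzyloxy)-5-[4-(benzyloxy)benzyl]-2-hydroxybenzaldehyde | O=Cc1c(O)cc(OCc2ccccc2)c(Cc2ccc(OCc3ccccc3)cc2)c1OCc1ccccc1
F10 | step 5 | 3,5-bis(benzyloxy)-4-[4-(benzyloxy)benzyl]-2-vinylphenol | C=Cc1c(O)cc(OCc2ccccc2)c(Cc2ccc(OCc3ccccc3)cc2)c1OCc1ccccc1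
F11 | step 5 | 1,3-bis(benzyloxy)-2-[4-(benzyloxy)benzyl]-5-{[(1S)-1-[4-(benzyloxy)phenyl]prop-2-en-1-yl]oxy}-4-vinylbenzene | C=C[C@@H](c1ccc(OCc2ccccc2)cc1)Oc1cc(OCc2ccccc2)c(Cc2ccc(OCc3ccccc3)cc2)c(OCc2ccccc2)c1C=C
A1 | alternative 1 | (2R,3R)-3-(benzyloxy)-6-[4-(benzyloxy)benzyl]-2-[4-(benzyloxy)phenyl]-5-hydroxy-7-[(triisopropylsilyl)oxy]chroman-4-one | O=C1c2c(O)c(Cc3ccc(OCc4ccccc4)cc3)c(O[Si](C(C)C)(C(C)C)C(C)C)cc2O[C@H](c2ccc(OCc3ccccc3)cc2)[C@H]1OCc1ccccc1
A2 | alternative 1 | (2R,3R)-3-(benzyloxy)-2-[4-(benzyloxy)phenyl]-6-(2-diazoacetyl)-2,3-dihydro-4H-pyran-4-one | O=C1C=C(C(=O)C=[N+]=[N-])O[C@H](c2ccc(OCc3ccccc3)cc2)[C@H]1OCc1ccccc1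
A3 | alternative 1 | {[3-[4-(benzyloxy)phenyl]prop-1-yn-1-yl]oxy}tri(propan-2-yl)silane | CC(C)[Si](OC#CCc1ccc(OCc2ccccc2)cc1)(C(C)C)C(C)C
A4 | alternative 2 | (2R,3R)-5,7-bis(benzyloxy)-6-[4-(benzyloxy)benzyl]-2-[4-(benzyloxy)phenyl]-3-hydroxychroman-4-one (identical with 17) | O=C1c2c(OCc3ccccc3)c(Cc3ccc(OCc4ccccc4)cc3)c(OCc3ccccc3)cc2O[C@H](c2ccc(OCc3ccccc3)cc2)[C@H]1O
A5 | alternative 2 | (2R,3S)-4,6-bis(benzyloxy)-5-[4-(benzyloxy)benzyl]-2-[4-(benzyloxy)phenyl]-3-hydroxy-2,3-dihydro-1-benzofuran-3-carbaldehyde | O=C[C@]1(O)c2c(OCc3ccccc3)c(Cc3ccc(OCc4ccccc4)cc3)c(OCc3ccccc3)cc2O[C@@H]1c1ccc(OCc2ccccc2)cc1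
A6 | alternative 3 | (2R,3R)-3-(benzyloxy)-6-[4-(benzyloxy)benzyl]-2-[4-(benzyloxy)phenyl]-5,7-dihydroxychroman-4-one | O=C1c2c(O)c(Cc3ccc(OCc4ccccc4)cc3)c(O)cc2O[C@H](c2ccc(OCc3ccccc3)cc2)[C@H]1OCc1ccccc1
A7 | alternative 3 | (2R,3R)-3-(benzyloxy)-2-[4-(benzyloxy)phenyl]-5-bromo-2,3-dihydro-4H-pyran-4-one | O=C1C(Br)=CO[C@H](c2ccc(OCc3ccccc3)cc2)[C@H]1OCc1ccccc1
A8 | alternative 3 | {[2-[4-(benzyloxy)benzyl]-1-methoxybuta-1,3-diene-1,3-diyl]bis(oxy)}bis(trimethylsilane) | C=C(O[Si](C)(C)C)C(Cc1ccc(OCc2ccccc2)cc1)=C(OC)O[Si](C)(C)C
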